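The earlier runs and the new flask are calculated for substances that don't exist; noise was put on by code.

How much target and third product will the flask hold at 15 min?

- the target standing at 15 min, as a percentage of the starting material charged
- the third product standing at 15 min, as a percentage of the starting material charged

| flask | starting material | protic impurity | remark | time |
|---|---|---|---|---|
| green | 20 mM | 0.27 mM | run made earlier |  |
| red | 20 mM | 0.60 mM | run made earlier |  |
| ochre | 40 mM | 0.40 mM | run made earlier |  |
| flask | 20 mM | 0.400 mM |  | 15 min |

| run | time / min | target / % | third product / % |
|---|---|---|---|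
| green | 3.00 | 88 | 2 |
| green | 6.00 | 94 | 2 |
| green | 10.0 | 97 | 2 |
| green | 12.0 | 98 | 2 |
| green | 15.0 | 96 | 2 |
| red | 3.00 | 87 | 2 |
| red | 6.00 | 92 | 5 |
| red | 10.0 | 94 | 2 |
| red | 12.0 | 93 | 3 |
| red | 15.0 | 96 | 1 |
| ochre | 1.33 | 60 | 0 |
| ochre | 4.00 | 91 | 4 |
| ochre | 8.00 | 93 | 3 |
| ochre | 10.0 | 97 | 1 |
| ochre | 15.0 | 98 | 0 |

(each reading ± 1.5 percentage points)

- in a conversion other conformer counts as not yet reacted; third conformer counts as reacted

The zero of the scale is a flask with one path, in which every starting material becomes target; the reckoning then subtracts losses. Supposing that each protic impurity takes one substrate, which makes it the limiting reagent of that loss, the first loss is the ratio of charges: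

s = 2.00%

The second loss is x, third product. Its means over 5 readings are 2.00% (green), 2.60% (red) and 1.60% (ochre), each good to 0.67 percentage points, so they are read as one level:

x = 2.07%

C = 100% − s − x = 95.9%

This ceiling C, the plateau of target once starting material has reacted, has one weak link: a flat x. Reforged on red, C becomes 94.9% against late readings averaging 94.3%; on green, 96.6% against 97.0%. Green's first reading gives an apparent first-order constant k = 0.807 min⁻¹, so the flask should stand on its ceiling at the asked time.

The forecast gives 96.5% target and 2% third product, holding that the averages of third product “roughly track impurity/starting material”, whereas this reckoning keeps x flat.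

The flask gives 95.1% and 2.01%, so the forecast held.

    starting material ⇌ other conformer (K = 0.0220, k = 2.30 s⁻¹)
    other conformer → isomer of the product (k = 0.00500 s⁻¹)
    third conformer → third product (k = 0.130 s⁻¹)
    other conformer + protic impurity → quenched substrate (k = 160 L mol⁻¹ s⁻¹)
    starting material → target (k = 0.0130 s⁻¹)
    2 other conformer → homo dimer (k = 1.00 L mol⁻¹ s⁻¹)
    other conformer ⇌ third conformer (K = 2.60, k = 0.0130 s⁻¹)

The flask's target at the asked time lies 0.80 points under C, and the flask holds 0.805% of isomer of the product, which C does not contain, while its quenched substrate stands at 1.99%, the size of s. With the back reaction of other conformer to starting material struck out, the flask's third product goes from 2.01% to 36.9%, so that return holds it down.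

Stopped at time t = 4.0 min, the same flask should show C(1 − exp(−kt)) = 92.1% target; the computed neighbour holds 91.1%, with 4.1% of starting material left.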